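## Retrosynthetic overview

1. The side chain is cut between its third and fourth carbons (counted from the ring): a Julia–Kocienski olefination joins a phthalide aldehyde (fragment A, 16 of the 29 heavy atoms of the target) to a tetrazolyl sulfone (fragment B, 13). Hydrogenation (alkene and benzyl ether) and acid unmasking of the hydroxy ketone follow.
2. Fragment A: resorcinol → Kolbe–Schmitt acid → 4-OBn/2-OMe diethylamide → directed ortho-metalation/formylation → Brown allylation (sets the ring stereocentre, S) → lactonisation → hydroboration → aldehyde.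
3. Fragment B: (S)-γ-valerolactone (brings the carbinol stereocentre, S) → Weinreb amide → hex-5-enyl ketone → dioxolane → hydroboration → Mitsunobu sulfide → sulfone.
4. Rings: the benzene ring is bought with resorcinol. The γ-lactone (phthalide) ring is closed in fragment A before the coupling. The dioxolane is a temporary ring opened in the last step.

Assumption: alkene 27 is drawn as the E isomer but is carried on as an E/Z mixture, since the double bond is hydrogenated in step 19.

Abbreviations: Bn = benzyl; TBS = tert-butyldimethylsilyl; PT = 1-phenyl-1H-tetrazol-5-yl; Ipc = isopinocampheyl; 9-BBN = 9-borabicyclo[3.3.1]nonane.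

## Fragment A

Step 1
Reactants: 1 resorcinol
Product: 2 2,4-dihydroxybenzoic acid
Conditions: KHCO3 (5 equiv), H2O, CO2 stream, 100 °C; then conc. HCl
Reagents that add atoms: potassium hydrogencarbonate, [K+].OC([O-])=O (delivers carbon dioxide, O=C=O)
Why: Kolbe–Schmitt carboxylation of the electron-rich resorcinol ring occurs ortho to one hydroxyl and para to the other, giving β-resorcylic acid as one regioisomer.

Step 2
Reactants: 2 2,4-dihydroxybenzoic acid
Product: 3 methyl 2,4-dihydroxybenzoate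
Conditions: MeOH, H2SO4 (cat.), reflux
Reagents that add atoms: methanol, CO
Why: Fischer esterification in excess methanol converts the acid to its methyl ester and leaves both phenols free.

Step 3
Reactants: 3 methyl 2,4-dihydroxybenzoate
Product: 4 methyl 4-(benzyloxy)-2-hydroxybenzoate
Conditions: BnBr (1.05 equiv), K2CO3 (1.1 equiv), acetone, reflux
Reagents that add atoms: benzyl bromide, BrCc1ccccc1
Why: Williamson etherification is selective for the 4-OH because the 2-OH is tied up in a hydrogen bond to the ester carbonyl.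

Step 4
Reactants: 4 methyl 4-(benzyloxy)-2-hydroxybenzoate
Product: 5 methyl 4-(benzyloxy)-2-methoxybenzoate
Conditions: MeI (2 equiv), K2CO3 (2 equiv), DMF, 60 °C
Reagents that add atoms: iodomethane, CI
Why: Williamson etherification under more forcing conditions methylates the remaining hydrogen-bonded 2-OH.

Step 5
Reactants: 5 methyl 4-(benzyloxy)-2-methoxybenzoate
Product: 6 4-(benzyloxy)-N,N-diethyl-2-methoxybenzamide
Conditions: AlMe3 (2.5 equiv), Et2NH (2.5 equiv), toluene, 0 °C → 90 °C; then aq. potassium sodium tartrate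
Reagents that add atoms: diethylamine, CCNCC
Why: Weinreb-type aminolysis by the aluminium amide Me2AlNEt2 turns the ester directly into the tertiary amide that serves as the ortho-directing group.

Step 6
Reactants: 6 4-(benzyloxy)-N,N-diethyl-2-methoxybenzamide
Product: 8 4-(benzyloxy)-N,N-diethyl-2-formyl-6-methoxybenzamide, via aryllithium 7 (not isolated)
Conditions: s-BuLi (1.2 equiv), TMEDA (1.2 equiv), THF, −78 °C, 1 h; DMF (3 equiv), −78 → 0 °C; then 1 M HCl
Reagents that add atoms: N,N-dimethylformamide, CN(C)C=O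
Why: Directed ortho-metalation: the tertiary amide, the strongest director on the ring, guides s-BuLi/TMEDA to its only free ortho position, and the aryllithium is formylated by DMF.

Step 7
Reactants: 8 4-(benzyloxy)-N,N-diethyl-2-formyl-6-methoxybenzamide
Product: 10 4-(benzyloxy)-N,N-diethyl-2-[(1S)-1-hydroxybut-3-en-1-yl]-6-methoxybenzamide, via borinate ester 9 (not isolated)
Conditions: (−)-Ipc2BOMe (1.5 equiv), allylmagnesium bromide (1.4 equiv), Et2O, 0 °C → rt, 1 h; then 8, Et2O/THF, −78 °C, 3 h; then 3 M NaOH, 30% H2O2, 0 °C → rt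
Reagents that add atoms: allylmagnesium bromide, C=CC[Mg]Br
Why: Brown asymmetric allylboration: (−)-Ipc2B(allyl), made in the flask from the (+)-α-pinene-derived borinate, delivers allyl through a closed chair transition state to the Si face of the aryl aldehyde, setting the carbinol centre as S (the sense known for benzaldehyde), and alkaline peroxide frees the alcohol.

Step 8
Reactants: 10 4-(benzyloxy)-N,N-diethyl-2-[(1S)-1-hydroxybut-3-en-1-yl]-6-methoxybenzamide
Product: 11 (3S)-3-allyl-5-(benzyloxy)-7-methoxyisobenzofuran-1(3H)-one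
Conditions: TsOH·H2O (1.2 equiv), toluene, 80 °C
Reagents that add atoms: none
Why: Acid-promoted lactonisation (intramolecular N→O acyl transfer) closes the five-membered phthalide with loss of diethylamine and does not touch the C–O bond of the stereocentre, so S is retained.

Step 9
Reactants: 11 (3S)-3-allyl-5-(benzyloxy)-7-methoxyisobenzofuran-1(3H)-one
Product: 13 (3S)-5-(benzyloxy)-3-(3-hydroxypropyl)-7-methoxyisobenzofuran-1(3H)-one, via B-alkyl-9-BBN adduct 12 (not isolated)
Conditions: 9-BBN (0.5 M in THF, 1.5 equiv), 0 °C → rt; then NaBO3·4H2O, THF/H2O, rt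
Reagents that add atoms: sodium perborate (NaBO3·4H2O), [Na+].[Na+].O[B-]1(O)OO[B-](O)(O)OO1
Why: Anti-Markovnikov hydroboration with bulky 9-BBN is selective for the terminal alkene over the lactone, and mild perborate oxidation gives the primary alcohol without opening the lactone.

Step 10
Reactants: 13 (3S)-5-(benzyloxy)-3-(3-hydroxypropyl)-7-methoxyisobenzofuran-1(3H)-one
Product: 14 (3S)-5-(benzyloxy)-7-methoxy-3-(3-oxopropyl)isobenzofuran-1(3H)-one
Conditions: Dess–Martin periodinane (1.3 equiv), NaHCO3, CH2Cl2, 0 °C → rt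
Reagents that add atoms: none
Why: Dess–Martin oxidation takes the primary alcohol to the aldehyde under buffered conditions, and the aldehyde has no β-leaving group and is remote from the stereocentre.

## Fragment B

Step 11
Reactants: 15 (S)-γ-valerolactone
Product: 16 (4S)-4-hydroxy-N-methoxy-N-methylpentanamide
Conditions: MeNH(OMe)·HCl (3 equiv), AlMe3 (3 equiv), CH2Cl2, 0 °C → rt; then aq. potassium sodium tartrate
Reagents that add atoms: N,O-dimethylhydroxylamine hydrochloride, CNOC.Cl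
Why: Weinreb aminolysis with the aluminium amide opens the lactone by acyl–oxygen cleavage, so the S carbinol centre is carried over unchanged.

Step 12
Reactants: 16 (4S)-4-hydroxy-N-methoxy-N-methylpentanamide
Product: 17 (4S)-4-[(tert-butyldimethylsilyl)oxy]-N-methoxy-N-methylpentanamide
Conditions: t-BuMe2SiCl (1.2 equiv), imidazole (2.5 equiv), DMF, rt
Reagents that add atoms: tert-butyldimethylsilyl chloride, CC(C)(C)[Si](C)(C)Cl
Why: Silyl ether formation stops relactonisation of the γ-hydroxy amide and masks the alcohol for the organometallic steps.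

Step 13
Reactants: 17 (4S)-4-[(tert-butyldimethylsilyl)oxy]-N-methoxy-N-methylpentanamide and 18 6-bromohex-1-ene
Product: 20 (2S)-2-[(tert-butyldimethylsilyl)oxy]undec-10-en-5-one, via hex-5-enylmagnesium bromide 19 (not isolated)
Conditions: 18, Mg turnings, I2 (crystal), THF, rt → 40 °C; then 17, THF, 0 °C → rt; cold 1 M HCl
Reagents that add atoms: none
Why: Grignard addition to a Weinreb amide stops at the ketone because the chelated tetrahedral intermediate only collapses on work-up.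

Step 14
Reactants: 20 (2S)-2-[(tert-butyldimethylsilyl)oxy]undec-10-en-5-one
Product: 21 2-(hex-5-en-1-yl)-2-[(3S)-3-(TBS-oxy)butyl]-1,3-dioxolane
Conditions: (Me3SiOCH2)2 (2 equiv), Me3SiOTf (5 mol%), CH2Cl2, −78 → −20 °C; then pyridine, aq. NaHCO3
Reagents that add atoms: 1,2-bis(trimethylsilyloxy)ethane, C[Si](C)(C)OCCO[Si](C)(C)C
Why: Noyori ketalisation protects the ketone at low temperature under aprotic conditions that spare the TBS ether and the alkene.

Step 15
Reactants: 21 2-(hex-5-en-1-yl)-2-[(3S)-3-(TBS-oxy)butyl]-1,3-dioxolane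
Product: 23 6-{2-[(3S)-3-(TBS-oxy)butyl]-1,3-dioxolan-2-yl}hexan-1-ol, via B-alkyl-9-BBN adduct 22 (not isolated)
Conditions: 9-BBN (0.5 M in THF, 1.5 equiv), 0 °C → rt; then 3 M NaOH, 30% H2O2, 0 °C → rt
Reagents that add atoms: hydrogen peroxide, OO
Why: Hydroboration–oxidation with 9-BBN gives the anti-Markovnikov primary alcohol, and ketal and silyl ether are stable to the basic peroxide.

Step 16
Reactants: 23 6-{2-[(3S)-3-(TBS-oxy)butyl]-1,3-dioxolan-2-yl}hexan-1-ol
Product: 24 5-[(6-{2-[(3S)-3-(TBS-oxy)butyl]-1,3-dioxolan-2-yl}hexyl)sulfanyl]-1-phenyl-1H-tetrazole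
Conditions: 1-phenyl-1H-tetrazole-5-thiol (1.3 equiv), PPh3 (1.3 equiv), DIAD (1.3 equiv), THF, 0 °C → rt
Reagents that add atoms: 1-phenyl-1H-tetrazole-5-thiol, Sc1nnnn1-c1ccccc1
Why: Mitsunobu reaction: the acidic heteroaryl thiol displaces the activated primary alcohol with clean S-alkylation under neutral conditions.

Step 17
Reactants: 24 5-[(6-{2-[(3S)-3-(TBS-oxy)butyl]-1,3-dioxolan-2-yl}hexyl)sulfanyl]-1-phenyl-1H-tetrazole
Product: 25 5-[(6-{2-[(3S)-3-(TBS-oxy)butyl]-1,3-dioxolan-2-yl}hexyl)sulfonyl]-1-phenyl-1H-tetrazole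
Conditions: (NH4)6Mo7O24·4H2O (10 mol%), 30% H2O2 (5 equiv), EtOH, 0 °C → rt
Reagents that add atoms: hydrogen peroxide, OO
Why: Molybdate-catalysed peroxide oxidation takes the sulfide to the sulfone without affecting the ketal or the silyl ether.

## Coupling and end game

Step 18
Reactants: 25 5-[(6-{2-[(3S)-3-(TBS-oxy)butyl]-1,3-dioxolan-2-yl}hexyl)sulfonyl]-1-phenyl-1H-tetrazole and 14 (3S)-5-(benzyloxy)-7-methoxy-3-(3-oxopropyl)isobenzofuran-1(3H)-one
Product: 27 (3S)-5-(benzyloxy)-3-[(3E)-9-{2-[(3S)-3-(TBS-oxy)butyl]-1,3-dioxolan-2-yl}non-3-en-1-yl]-7-methoxyisobenzofuran-1(3H)-one, via potassium sulfonyl carbanion 26 (not isolated)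
Conditions: 25 (1.2 equiv), KN(SiMe3)2 (1.15 equiv), THF, −78 °C, 30 min; then 14, −78 °C → rt; then H2O
Reagents that add atoms: none
Why: Julia–Kocienski olefination: the pre-formed sulfonyl carbanion adds to the aldehyde and Smiles rearrangement with loss of SO2 and the tetrazolone joins the two fragments as an alkene, while pre-forming the anion with a slight deficit of base keeps free base away from the lactone.

Step 19
Reactants: 27 (3S)-5-(benzyloxy)-3-[(3E)-9-{2-[(3S)-3-(TBS-oxy)butyl]-1,3-dioxolan-2-yl}non-3-en-1-yl]-7-methoxyisobenzofuran-1(3H)-one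
Product: 28 (3S)-3-(9-{2-[(3S)-3-(TBS-oxy)butyl]-1,3-dioxolan-2-yl}nonyl)-5-hydroxy-7-methoxyisobenzofuran-1(3H)-one
Conditions: H2 (1 atm), 10% Pd/C, EtOAc, rt
Reagents that add atoms: none
Why: Heterogeneous catalytic hydrogenation saturates both alkene isomers and hydrogenolyses the aryl benzyl ether in one operation, while the lactone C–O bond, held in the plane of the arene, is not cleaved.

Step 20
Reactants: 28 (3S)-3-(9-{2-[(3S)-3-(TBS-oxy)butyl]-1,3-dioxolan-2-yl}nonyl)-5-hydroxy-7-methoxyisobenzofuran-1(3H)-one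
Product: 29 (3S)-5-hydroxy-3-[(13S)-13-hydroxy-10-oxotetradecyl]-7-methoxyisobenzofuran-1(3H)-one
Conditions: 1 M aq. HCl/THF (1:2), rt
Reagents that add atoms: water, O
Why: Acid hydrolysis removes the dioxolane and the TBS ether together and unveils the γ-hydroxy ketone without touching either stereocentre.

## Compound list

1 | resorcinol | Oc1cccc(O)c1 | starting material
2 | 2,4-dihydroxybenzoic acid | OC(=O)c1ccc(O)cc1O | intermediate
3 | methyl 2,4-dihydroxybenzoate | COC(=O)c1ccc(O)cc1O | intermediate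
4 | methyl 4-(benzyloxy)-2-hydroxybenzoate | COC(=O)c1ccc(OCc2ccccc2)cc1O | intermediate
5 | methyl 4-(benzyloxy)-2-methoxybenzoate | COC(=O)c1ccc(OCc2ccccc2)cc1OC | intermediate
6 | 4-(benzyloxy)-N,N-diethyl-2-methoxybenzamide | CCN(CC)C(=O)c1ccc(OCc2ccccc2)cc1OC | intermediate
7 | [5-(benzyloxy)-2-(diethylcarbamoyl)-3-methoxyphenyl]lithium | CCN(CC)C(=O)c1c([Li])cc(OCc2ccccc2)cc1OC | intermediate
8 | 4-(benzyloxy)-N,N-diethyl-2-formyl-6-methoxybenzamide | CCN(CC)C(=O)c1c(C=O)cc(OCc2ccccc2)cc1OC | intermediate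
9 | diisopinocampheylborinate ester of the (S)-homoallylic alcohol 10 (O–B(Ipc)2) | CCN(CC)C(=O)c1c(OC)cc(OCc2ccccc2)cc1[C@H](CC=C)OB([C@@H]3C[C@@H]4C[C@H]([C@H]3C)C4(C)C)[C@@H]3C[C@@H]4C[C@H]([C@H]3C)C4(C)C | intermediate
10 | 4-(benzyloxy)-N,N-diethyl-2-[(1S)-1-hydroxybut-3-en-1-yl]-6-methoxybenzamide | CCN(CC)C(=O)c1c(OC)cc(OCc2ccccc2)cc1[C@@H](O)CC=C | intermediate
11 | (3S)-3-allyl-5-(benzyloxy)-7-methoxyisobenzofuran-1(3H)-one | COc1cc(OCc3ccccc3)cc2c1C(=O)O[C@H]2CC=C | intermediate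
12 | (3S)-5-(benzyloxy)-3-[3-(9-borabicyclo[3.3.1]nonan-9-yl)propyl]-7-methoxyisobenzofuran-1(3H)-one | COc1cc(OCc3ccccc3)cc2c1C(=O)O[C@H]2CCCB4C5CCCC4CCC5 | intermediate
13 | (3S)-5-(benzyloxy)-3-(3-hydroxypropyl)-7-methoxyisobenzofuran-1(3H)-one | COc1cc(OCc3ccccc3)cc2c1C(=O)O[C@H]2CCCO | intermediate
14 | (3S)-5-(benzyloxy)-7-methoxy-3-(3-oxopropyl)isobenzofuran-1(3H)-one | COc1cc(OCc3ccccc3)cc2c1C(=O)O[C@H]2CCC=O | intermediate
15 | (S)-γ-valerolactone, (5S)-5-methyloxolan-2-one | C[C@H]1CCC(=O)O1 | starting material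
16 | (4S)-4-hydroxy-N-methoxy-N-methylpentanamide | CON(C)C(=O)CC[C@H](C)O | intermediate
17 | (4S)-4-[(tert-butyldimethylsilyl)oxy]-N-methoxy-N-methylpentanamide | CON(C)C(=O)CC[C@H](C)O[Si](C)(C)C(C)(C)C | intermediate
18 | 6-bromohex-1-ene | BrCCCCC=C | starting material
19 | hex-5-enylmagnesium bromide | C=CCCCC[Mg]Br | intermediate
20 | (2S)-2-[(tert-butyldimethylsilyl)oxy]undec-10-en-5-one | C=CCCCCC(=O)CC[C@H](C)O[Si](C)(C)C(C)(C)C | intermediate
21 | 2-(hex-5-en-1-yl)-2-[(3S)-3-(TBS-oxy)butyl]-1,3-dioxolane | C=CCCCCC1(CC[C@H](C)O[Si](C)(C)C(C)(C)C)OCCO1 | intermediate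
22 | 9-(6-{2-[(3S)-3-(TBS-oxy)butyl]-1,3-dioxolan-2-yl}hexyl)-9-borabicyclo[3.3.1]nonane | B1(C2CCCC1CCC2)CCCCCCC3(CC[C@H](C)O[Si](C)(C)C(C)(C)C)OCCO3 | intermediate
23 | 6-{2-[(3S)-3-(TBS-oxy)butyl]-1,3-dioxolan-2-yl}hexan-1-ol | OCCCCCCC1(CC[C@H](C)O[Si](C)(C)C(C)(C)C)OCCO1 | intermediate
24 | 5-[(6-{2-[(3S)-3-(TBS-oxy)butyl]-1,3-dioxolan-2-yl}hexyl)sulfanyl]-1-phenyl-1H-tetrazole | c1ccc(cc1)-n1nnnc1SCCCCCCC2(CC[C@H](C)O[Si](C)(C)C(C)(C)C)OCCO2 | intermediate
25 | 5-[(6-{2-[(3S)-3-(TBS-oxy)butyl]-1,3-dioxolan-2-yl}hexyl)sulfonyl]-1-phenyl-1H-tetrazole | O=S(=O)(CCCCCCC1(CC[C@H](C)O[Si](C)(C)C(C)(C)C)OCCO1)c1nnnn1-c1ccccc1 | intermediate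
26 | potassium salt of the α-sulfonyl carbanion of 25 | [K+].O=S(=O)([CH-]CCCCCC1(CC[C@H](C)O[Si](C)(C)C(C)(C)C)OCCO1)c1nnnn1-c1ccccc1 | intermediate
27 | (3S)-5-(benzyloxy)-3-[(3E)-9-{2-[(3S)-3-(TBS-oxy)butyl]-1,3-dioxolan-2-yl}non-3-en-1-yl]-7-methoxyisobenzofuran-1(3H)-one (formed as E/Z mixture) | COc1cc(OCc3ccccc3)cc2c1C(=O)O[C@H]2CC/C=C/CCCCCC4(CC[C@H](C)O[Si](C)(C)C(C)(C)C)OCCO4 | intermediate
28 | (3S)-3-(9-{2-[(3S)-3-(TBS-oxy)butyl]-1,3-dioxolan-2-yl}nonyl)-5-hydroxy-7-methoxyisobenzofuran-1(3H)-one | COc1cc(O)cc2c1C(=O)O[C@H]2CCCCCCCCCC3(CC[C@H](C)O[Si](C)(C)C(C)(C)C)OCCO3 | intermediate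
29 | (3S)-5-hydroxy-3-[(13S)-13-hydroxy-10-oxotetradecyl]-7-methoxyisobenzofuran-1(3H)-one | COc1cc(O)cc2c1C(=O)O[C@H]2CCCCCCCCCC(=O)CC[C@H](C)O | target

## Step count and risks

Total step count: 20 (fragment A steps 1–10, fragment B steps 11–17, end game steps 18–20).
Longest linear sequence: 13 steps (1–10, then 18–20); the other branch is 10 steps (11–17, then 18–20).

The three steps most likely to fail:

**Step 6 (ortho-lithiation of the benzyl ether amide).** s-BuLi may also attack the benzylic CH2 of the ether or the position between the two oxygens. The fallback sets out from 6 and comes back at 8, and runs the metalation on a substrate that has no benzylic ether and is shielded on both sides of the 4-oxygen. Hydrogenolysis of 6 (H2, Pd/C, EtOH) gives N,N-diethyl-4-hydroxy-2-methoxybenzamide F1. Silylation (i-Pr3SiCl, imidazole, DMF) gives N,N-diethyl-2-methoxy-4-[(triisopropylsilyl)oxy]benzamide F2. s-BuLi/TMEDA at −78 °C then gives {2-(diethylcarbamoyl)-3-methoxy-5-[(triisopropylsilyl)oxy]phenyl}lithium F3, which is not isolated, and DMF gives N,N-diethyl-2-formyl-6-methoxy-4-[(triisopropylsilyl)oxy]benzamide F4. Bu4NF/AcOH in THF frees N,N-diethyl-2-formyl-4-hydroxy-6-methoxybenzamide F5, and BnBr/K2CO3 in acetone returns to 8.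

**Step 7 (enantioselectivity of the allylboration next to a bulky, Lewis-basic ortho amide).** The fallback sets out from 6 (through aryllithium 7) and comes back at 13; it sets the stereocentre by asymmetric ketone reduction instead of allylation. Aryllithium 7 is trapped with γ-butyrolactone at −78 °C to give 4-(benzyloxy)-N,N-diethyl-2-(4-hydroxybutanoyl)-6-methoxybenzamide F6. Noyori asymmetric transfer hydrogenation with RuCl[(S,S)-TsDPEN](p-cymene) in HCO2H/Et3N (the catalyst that gives (S)-1-arylalkanols) gives 4-(benzyloxy)-N,N-diethyl-2-[(1S)-1,4-dihydroxybutyl]-6-methoxybenzamide F7. TsOH in toluene at 80 °C closes the five-membered lactone through the benzylic hydroxyl and gives 13.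

**Step 18 (carbanion olefination in the presence of the base-sensitive phthalide aldehyde).** The fallback sets out from 13 and from 21 (through borane 22) and comes back at 28; it replaces the olefination by an alkyl–alkyl cross-coupling. Appel bromination of 13 (CBr4, PPh3, CH2Cl2) gives (3S)-5-(benzyloxy)-3-(3-bromopropyl)-7-methoxyisobenzofuran-1(3H)-one F8. Suzuki–Miyaura coupling of F8 with borane 22 (made from 21 and 9-BBN as in step 15, without oxidation) under Pd(OAc)2/PCy3, K3PO4·H2O, THF, rt gives the saturated benzyl ether (3S)-5-(benzyloxy)-3-(9-{2-[(3S)-3-(TBS-oxy)butyl]-1,3-dioxolan-2-yl}nonyl)-7-methoxyisobenzofuran-1(3H)-one F9. Hydrogenolysis (H2, Pd/C, EtOAc) gives 28.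

## Further compounds

F1 | step 6 | N,N-diethyl-4-hydroxy-2-methoxybenzamide | CCN(CC)C(=O)c1ccc(O)cc1OC
F2 | step 6 | N,N-diethyl-2-methoxy-4-[(triisopropylsilyl)oxy]benzamide | CCN(CC)C(=O)c1ccc(O[Si](C(C)C)(C(C)C)C(C)C)cc1OC
F3 | step 6 | {2-(diethylcarbamoyl)-3-methoxy-5-[(triisopropylsilyl)oxy]phenyl}lithium | CCN(CC)C(=O)c1c([Li])cc(O[Si](C(C)C)(C(C)C)C(C)C)cc1OC
F4 | step 6 | N,N-diethyl-2-formyl-6-methoxy-4-[(triisopropylsilyl)oxy]benzamide | CCN(CC)C(=O)c1c(C=O)cc(O[Si](C(C)C)(C(C)C)C(C)C)cc1OC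
F5 | step 6 | N,N-diethyl-2-formyl-4-hydroxy-6-methoxybenzamide | CCN(CC)C(=O)c1c(C=O)cc(O)cc1OC
F6 | step 7 | 4-(benzyloxy)-N,N-diethyl-2-(4-hydroxybutanoyl)-6-methoxybenzamide | CCN(CC)C(=O)c1c(OC)cc(OCc2ccccc2)cc1C(=O)CCCO
F7 | step 7 | 4-(benzyloxy)-N,N-diethyl-2-[(1S)-1,4-dihydroxybutyl]-6-methoxybenzamide | CCN(CC)C(=O)c1c(OC)cc(OCc2ccccc2)cc1[C@@H](O)CCCO
F8 | step 18 | (3S)-5-(benzyloxy)-3-(3-bromopropyl)-7-methoxyisobenzofuran-1(3H)-one | COc1cc(OCc3ccccc3)cc2c1C(=O)O[C@H]2CCCBr
F9 | step 18 | (3S)-5-(benzyloxy)-3-(9-{2-[(3S)-3-(TBS-oxy)butyl]-1,3-dioxolan-2-yl}nonyl)-7-methoxyisobenzofuran-1(3H)-one | COc1cc(OCc3ccccc3)cc2c1C(=O)O[C@H]2CCCCCCCCCC4(CC[C@H](C)O[Si](C)(C)C(C)(C)C)OCCO4
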